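Product beyond 95.0% of the starting material is impossible in dawn if each product takes up one partner, because partner, the smaller charge, stands at 0.475 M against 0.50 M of starting material. That ceiling is loose, and the blue run gives a closer one.

| flask | starting material | partner | initiator | remark | time |
|---|---|---|---|---|---|
| blue | 0.50 M | 0.475 M | 65 mM | run made earlier |  |
| grey | 0.25 M | 0.475 M | 65 mM | run made earlier |  |
| violet | 0.38 M | 0.475 M | 65 mM | run made earlier |  |
| dusk | 0.50 M (fed, over 12.5 min) | 0.475 M | 65 mM | all but starting material at the start; starting material goes in evenly over 12.5 min, the run ends at 25 min | 25 min |
| winter | 0.50 M | 0.475 M | 65 mM | a single well-mixed tank run continuously and read at steady state, 25 min in it on average |  |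
| noon | 0.50 M | 0.475 M (fed, over 12.5 min) | 65 mM | a stirred flask in which partner is dosed at a steady rate over 12.5 min without added volume, worked up at 25 min | 25 min |
| dawn | 0.50 M | 0.475 M | 65 mM | a closed flask charged with all of it at once and left for 25 min | 25 min |

- blue (time / min: product / %): 4.00: 18.5; 8.00: 32.3; 12.0: 40.5; 15.0: 44.6
- grey (time / min: product / %): 4.00: 26.8; 8.00: 43.1; 12.0: 54.5; 15.0: 60.8
- violet (time / min: product / %): 2.00: 11.3; 5.00: 24.7; 10.0: 41.3; 15.0: 50.5

(readings scatter by 0.5 percentage points)

1. the set-up with the highest amount of product at the outlet or at the end, in percent of the starting material put in ("none" if the first two lie within 2 percentage points) (dusk / winter / noon / dawn / none)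
2. amount of product at the outlet or at the end, in percent of the starting material put in, dusk
3. amount of product at the outlet or at the end, in percent of the starting material put in, winter
4. amount of product at the outlet or at the end, in percent of the starting material put in, noon
5. amount of product at the outlet or at the end, in percent of the starting material put in, dawn

- the stated concentrations are those of everything mixed, before any reaction; amounts are the same in each set-up
- the numbers in the tables scatter by 0.5 percentage points (one standard deviation)
- the feed brings no volume worth counting
- the earlier runs were made in a closed, stirred flask

Dawn is the blue recipe in a closed flask, left longer, so the blue reading of 44.6% at 15.0 min serves as a floor for dawn. As a share of the charge per minute, blue makes 0.0462 min⁻¹ in its first interval but 0.0137 min⁻¹ in its last. Holding that last rate to 25 min gives a ceiling of 58.3%, provided the rate goes on falling.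

To tighten this, freeze the fade, the fraction of the rate lost each minute, read between the middles of those two intervals as 0.106 min⁻¹. The rate then halves every 6.54 min, and the reckoning here puts dawn at 51.8%. The feeds of dusk and noon last twice that half-time, so their reagents arrive late, and dawn should stand first.

The forecast also names dawn, with 52% there (49% to 56%), 44% for dusk, 39% for noon and 36% for winter. It reads from the runs that “initiator activity decays with a half-life of about 15 min”, whereas the fade reckoned here belongs to the whole blue rate. Its dawn lies inside the bracket.

The flasks give 54.2% for dawn, 44.7% for noon, 43.1% for dusk and 41.0% for winter.

    initiator → 2 initiating radical (k = 0.0909 min⁻¹)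
    starting material + initiating radical → capped initiator + first chain carrier (k = 11000 M⁻¹ s⁻¹)
    partner + first chain carrier → product + second chain carrier (k = 65800 M⁻¹ min⁻¹)
    starting material + second chain carrier → released group + first chain carrier (k = 57500 M⁻¹ min⁻¹)
    first chain carrier → ended carrier (k = 1770 min⁻¹)
    2 second chain carrier → ended chains (k = 2.00 × 10⁸ M⁻¹ s⁻¹)

Noon ends 5.7 percentage points above the forecast, holding ended carrier at 9.97% of the starting material against 4.55% in dawn. The figure from the frozen fade stands 2.4 points below dawn. Put on the grey run, the same fade carries its last reading of 60.8% to 71.8% at 25 min, and the grey flask left that long stands at 72.1%.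

Readings and results stem from a simulated flask for substances that don't exist, noise included.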